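**The two times.** The coupling partner is the limiting reagent in this flask: 0.480 M stands against 0.80 M of substrate. The readings show substrate lost about as fast as product gained, so I take the coupling as one to one, and the charges cap product at 60.0% of the substrate charged. How far the flask gets depends on two times: the time asked and the partner's half-life.

| flask | substrate | coupling partner | precatalyst | remark | time |
|---|---|---|---|---|---|
| theta | 1.1 M | 0.48 M | 4 mM | run made earlier |  |
| zeta | 1.8 M | 0.48 M | 4 mM | run made earlier |  |
| alpha | 0.80 M | 0.24 M | 4 mM | run made earlier |  |
| flask | 0.80 M | 0.480 M | 4.0 mM |  | 2.0 min |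

| run | time / s | product / % | substrate / % |
|---|---|---|---|
| theta | 10.0 | 4 | 99 |
| theta | 20.0 | 6 | 97 |
| theta | 40.0 | 14 | 84 |
| theta | 80.0 | 24 | 75 |
| zeta | 10.0 | 0 | 98 |
| zeta | 20.0 | 2 | 95 |
| zeta | 30.0 | 7 | 92 |
| zeta | 50.0 | 13 | 87 |
| zeta | 80.0 | 16 | 81 |
| alpha | 10.0 | 0 | 99 |
| alpha | 20.0 | 3 | 98 |
| alpha | 30.0 | 9 | 97 |
| alpha | 50.0 | 12 | 84 |
| alpha | 80.0 | 21 | 85 |

(scatter of a reading: 2 percentage points)

- what was read earlier has a scatter of 2 percentage points, one standard deviation

1. how much product the flask holds at 2.0 min, in percent of the substrate charged
2. how much substrate the flask holds at 2.0 min, in percent of the substrate charged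

**Reading the runs.** At 80.0 s, the readings put product at 0.264 M in theta and 0.288 M in zeta, despite more substrate, but at 0.168 M in alpha, with half the partner and also less substrate. So I treat the partner as pseudo-first-order. Theta's last product reading, with its scatter, leaves 45.0% of it, which gives a read value of 69.4 s for the half-life, the time in which the partner's amount falls by a factor of two.

**My count.** I carry that read value over to this flask, where 2.0 min is 1.73 half-lives, so I reckon on 30.2% of the partner left. That gives 41.9% product and 58.1% substrate.

**The forecast.** It says 43% product and 56% substrate, holding that “the partner caps the flask at 60% product”. My product lies 1.1 percentage points below its figure.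

**The result.** The flask gives 43.5% product and 56.3% substrate.

    substrate + free catalyst ⇌ catalyst intermediate A (K = 1.60 L mol⁻¹, k = 23.0 L mol⁻¹ s⁻¹)
    coupling partner + catalyst intermediate A → catalyst intermediate B (k = 7.00 L mol⁻¹ s⁻¹)
    catalyst intermediate B → free catalyst + product (k = 180 s⁻¹)
    precatalyst → free catalyst (k = 0.0600 s⁻¹)

**Partner left.** At 2.0 min, the flask holds 27% of the partner's charge, less than the 56% of the substrate's charge, and my count gave 30.2%. The same flask stopped at 30 s stands 0.432 half-lives along, so the count gives 15.5% product, while that flask holds 11.9%, with 16.5% of the catalyst charged still precatalyst.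

The earlier runs and the new flask are calculated for substances that don't exist; the scatter is artificial.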